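**Plan**
- Retrosynthesis: the ethyl and the two benzyl C–O bonds are cut last. The central benzene ring is then cut at two ring bonds, C(arm)–C(OEt) and C(acyl)–C(OH), with CO2 restored as a lactone bridge. The remaining cuts are the two CH–CH2 bonds joining the arms to a 3-oxoglutarate and the C(=O)–C(sp) bond of an ynone.
- Enabling feature: the benzene carbons alternate C- and O-substituents. The run arm-C, C–OH, arm-C, C–OH is C3, C4, C5, C6 of a 3,5-disubstituted 4,6-dioxy-2-pyrone (a bis-silylated 3-oxoglutaric anhydride). The acyl-bearing carbon and its C–O neighbour are the two sp carbons of a β-ethoxy ynone.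
- Forward: the two outer 2-pyrone rings are built first, functionalised at C3 and attached to di-tert-butyl 3-oxoglutarate. The six-membered anhydride ring is then closed and bis-silylated. The benzene ring forms last by [4+2] addition and CO2 loss, and BCl3 frees the hydroxyls.
- Stereochemistry: the single (R) centre is bought with (R)-2-methylbutanoic acid and carried through acylimidazole, Weinreb amide and ynone without enolising conditions. No other stereocentre persists.

Key step: step 12

Assumption: (R)-2-methylbutanoic acid is taken as a purchasable single enantiomer. The CH centres beside the central ketone in 10–13 are left unspecified because they become sp2 in 14.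

**Step 1**
Reactants: 1 3-pentanone
Product: 2 3-(trimethylsilyloxy)pent-2-ene (E/Z mixture)
Conditions: TMSCl, Et3N, DMF, 80 °C
Reagents that add atoms: chlorotrimethylsilane, C[Si](C)(C)Cl
Why: Thermodynamic enol silylation of a symmetrical ketone can give only one regioisomeric silyl enol ether, and its double-bond geometry is irrelevant.

**Step 2**
Reactants: 2 3-(trimethylsilyloxy)pent-2-ene; 3 malonyl dichloride
Product: 4 6-ethyl-4-hydroxy-5-methyl-2H-pyran-2-one
Conditions: Et2O, −78 °C → rt
Reagents that add atoms: none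
Why: In this known 4-hydroxy-2-pyrone synthesis the silyl enol ether is C-acylated by one acid chloride and the resulting 1,3-diketone enol is O-acylated by the second, which closes the ring with ethyl at C6 and methyl at C5.

**Step 3**
Reactants: 4 6-ethyl-4-hydroxy-5-methyl-2H-pyran-2-one
Product: 5 4-(benzyloxy)-6-ethyl-5-methyl-2H-pyran-2-one
Conditions: BnOH, PPh3, DIAD, THF, 0 °C → rt
Reagents that add atoms: benzyl alcohol, OCc1ccccc1
Why: Mitsunobu alkylation of the acidic 4-hydroxy-2-pyrone (a vinylogous acid) is known to occur on O4 and avoids the C3-benzylation that competes under basic alkylation.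

**Step 4**
Reactants: 5 4-(benzyloxy)-6-ethyl-5-methyl-2H-pyran-2-one
Product: 6 4-(benzyloxy)-3-bromo-6-ethyl-5-methyl-2H-pyran-2-one
Conditions: NBS, MeCN, rt, dark
Reagents that add atoms: N-bromosuccinimide, O=C1CCC(=O)N1Br
Why: Electrophilic bromination of a 4-alkoxy-2-pyrone occurs at the enol-ether carbon C3, the only unsubstituted ring position here, and polar conditions in the dark suppress allylic radical bromination.

**Step 5**
Reactants: 6 4-(benzyloxy)-3-bromo-6-ethyl-5-methyl-2H-pyran-2-one
Product: 7 4-(benzyloxy)-6-ethyl-3-(hydroxymethyl)-5-methyl-2H-pyran-2-one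
Conditions: Bu3SnCH2OH, Pd(PPh3)4 (5 mol %), dioxane, 90 °C
Reagents that add atoms: (tributylstannyl)methanol, OC[Sn](CCCC)(CCCC)CCCC
Why: Stille hydroxymethylation relies on oxidative addition of zerovalent palladium into the activated C3–Br bond and transfer of CH2OH from tin, which is precedented on aryl and vinyl bromides, while the benzyl ether and lactone are inert.

**Step 6**
Reactants: 7 4-(benzyloxy)-6-ethyl-3-(hydroxymethyl)-5-methyl-2H-pyran-2-one
Product: 8 4-(benzyloxy)-3-(bromomethyl)-6-ethyl-5-methyl-2H-pyran-2-one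
Conditions: CBr4, PPh3, CH2Cl2, 0 °C; used at once
Reagents that add atoms: tetrabromomethane, BrC(Br)(Br)Br
Why: Appel bromination converts the primary, benzylic-type alcohol to the bromide under neutral conditions that spare the vinylogous benzyl ester.

**Step 7**
Reactants: 9 di-tert-butyl 3-oxopentanedioate (di-tert-butyl 3-oxoglutarate); 8 4-(benzyloxy)-3-(bromomethyl)-6-ethyl-5-methyl-2H-pyran-2-one (2 equiv)
Product: 11 di-tert-butyl 2,4-bis[(4-benzyloxy-6-ethyl-5-methyl-2-oxo-2H-pyran-3-yl)methyl]-3-oxopentanedioate (diastereomer mixture), via monoalkylated keto diester 10 (not isolated)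
Conditions: NaH (2 × 1.05 equiv), 8 (2 × 1.0 equiv) in two cycles, THF, 0 °C → rt
Reagents that add atoms: none
Why: Sequential SN2 C-alkylation of the 3-oxoglutarate enolate places the second arm at C4 because the remaining unsubstituted methylene is the more acidic and less hindered site, and the two uncontrolled CH centres are flattened in steps 8 and 9.

**Step 8**
Reactants: 11 di-tert-butyl 2,4-bis[(4-benzyloxy-6-ethyl-5-methyl-2-oxo-2H-pyran-3-yl)methyl]-3-oxopentanedioate
Product: 13 3,5-bis[(4-benzyloxy-6-ethyl-5-methyl-2-oxo-2H-pyran-3-yl)methyl]-4-hydroxy-2H-pyran-2,6(3H)-dione (enol form of the 2,4-disubstituted 3-oxoglutaric anhydride), via keto diacid 12 (not isolated)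
Conditions: TFA, CH2Cl2, 0 °C; concentrate cold; then Ac2O, AcOH, 5–10 °C
Reagents that add atoms: none
Why: Acidolysis of the tert-butyl esters (E1 loss of isobutene) is followed at once by cold acetic anhydride dehydration, the standard route from acetonedicarboxylic acid to its cyclic anhydride, so the ring closes by 6-exo-trig acyl substitution before the β-keto acid can decarboxylate.

**Step 9**
Reactants: 13 3,5-bis[(4-benzyloxy-6-ethyl-5-methyl-2-oxo-2H-pyran-3-yl)methyl]-4-hydroxy-2H-pyran-2,6(3H)-dione
Product: 14 3,5-bis[(4-benzyloxy-6-ethyl-5-methyl-2-oxo-2H-pyran-3-yl)methyl]-4,6-bis(trimethylsilyloxy)-2H-pyran-2-one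
Conditions: TMSOTf (2.2 equiv), Et3N (2.5 equiv), Et2O–PhMe, 0 °C → rt; decant from the ammonium salt, concentrate under Ar, use crude
Reagents that add atoms: trimethylsilyl trifluoromethanesulfonate, C[Si](C)(C)OS(=O)(=O)C(F)(F)F
Why: O-silylation of an enolisable cyclic anhydride is known from the preparation of 2,5-bis(silyloxy)furans from succinic anhydrides and of the silyl enol ether of homophthalic anhydride, and here it is helped by the acidity of the ring CH and by formation of the aromatic 2-pyrone.

**Step 10**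
Reactants: 15 (R)-2-methylbutanoic acid
Product: 17 (R)-N-methoxy-N,2-dimethylbutanamide, via acyl imidazole 16 (not isolated)
Conditions: CDI, CH2Cl2, 0 °C → rt; then MeNHOMe·HCl, rt
Reagents that add atoms: N,O-dimethylhydroxylamine hydrochloride, CNOC.Cl
Why: Amide coupling through the acylimidazole is mild enough that the α-stereocentre of the branched acid, which carries no activating heteroatom, is not expected to epimerise.

**Step 11**
Reactants: 17 (R)-N-methoxy-N,2-dimethylbutanamide; 18 ethoxyethyne
Product: 21 (R)-1-ethoxy-4-methylhex-1-yn-3-one, via lithium ethoxyacetylide 19 (not isolated), via lithium hemiaminal adduct 20 (not isolated)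
Conditions: 18, n-BuLi, THF, −78 °C; then 17, −78 → −30 °C; inverse quench into cold 0.5 M HCl–Et2O; use promptly
Reagents that add atoms: none
Why: In this Weinreb ketone synthesis the lithium acetylide adds once to give a chelated tetrahedral adduct that survives until the cold acidic quench, so over-addition and base-mediated epimerisation are not expected, and protonating the liberated amine prevents its conjugate addition to the ynone.

**Step 12**
Reactants: 14 3,5-bis[(4-benzyloxy-6-ethyl-5-methyl-2-oxo-2H-pyran-3-yl)methyl]-4,6-bis(trimethylsilyloxy)-2H-pyran-2-one; 21 (R)-1-ethoxy-4-methylhex-1-yn-3-one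
Product: 24 (R)-1-{2-ethoxy-4,6-dihydroxy-3,5-bis[(4-benzyloxy-6-ethyl-5-methyl-2-oxo-2H-pyran-3-yl)methyl]phenyl}-2-methylbutan-1-one, via bicyclic lactone adduct 22 (not isolated), via bis-silyl aryl ether 23 (not isolated)
Conditions: PhMe, 80 °C, sealed tube, Ar; then 1 M HCl, THF, 0 °C
Reagents that add atoms: none
Why: Proposed new method: pyrone 14 is a cyclic 1,3-dioxygenated diene (C3=C4–C5=C6) whose nucleophilic terminus C3 adds to the ethoxy-bearing β-carbon of the push–pull ynone while the ketene-acetal carbon C6 bonds to the acyl-bearing α-carbon, either in a concerted asynchronous [4+2] cycloaddition or as a Mukaiyama–Michael addition followed by 6-endo closure of the allenyl enolate onto the silyloxy-stabilised cation at C6, and both paths give the 2-oxabicyclo[2.2.2]octadienone 22. Retro-[4+2] extrusion of CO2 from 22 is irreversible and leaves the hexasubstituted benzene ring of 23, so the one new ring is closed by the cycloaddition and aromatised by the cycloreversion, after which dilute acid frees the two phenols. The closest known reaction types are the Tamura annulation of enolisable homophthalic and glutaconic anhydrides with alkynes and the Diels–Alder/decarboxylation of 2-pyrones and of Brassard-type silyloxy dienes with acetylenic ketones. No stereocentre is created in the product, since the bridgeheads of 22 are lost with CO2, and the (R) centre of 21 is not at risk because the medium holds neither base nor strong acid. The step needs regioselectivity, which the matched polarisation of diene and alkyne should secure, and chemoselectivity for the central ring over the two arm pyrones, which should follow from the much higher HOMO of the bis(silyloxy) diene. The temperature is held below the onset of ethene loss from the ynol ether, and high pressure (about 12 kbar, CH2Cl2, rt) is the reserve against congestion at the two fully substituted termini.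

**Step 13**
Reactants: 24 (R)-1-{2-ethoxy-4,6-dihydroxy-3,5-bis[(4-benzyloxy-6-ethyl-5-methyl-2-oxo-2H-pyran-3-yl)methyl]phenyl}-2-methylbutan-1-one
Product: 25 (R)-1-{2,4,6-trihydroxy-3,5-bis[(6-ethyl-4-hydroxy-5-methyl-2-oxo-2H-pyran-3-yl)methyl]phenyl}-2-methylbutan-1-one (CNP0174567.1)
Conditions: BCl3 (excess), CH2Cl2, −78 → 0 °C; then H2O, 0 °C
Reagents that add atoms: none
Why: Boron trichloride should cleave the aryl ethyl ether through the six-membered chelate with the ortho ketone and remove both benzyl groups from the vinylogous esters by Lewis-acid dealkylation, while the fully substituted rings offer no site for C-benzylation and the low temperature protects the α-stereocentre.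

**Compound list**
1 | 3-pentanone | CCC(=O)CC | starting material
2 | 3-(trimethylsilyloxy)pent-2-ene (E/Z mixture) | CC=C(CC)O[Si](C)(C)C | intermediate
3 | malonyl dichloride | O=C(Cl)CC(=O)Cl | starting material
4 | 6-ethyl-4-hydroxy-5-methyl-2H-pyran-2-one | CCc1oc(=O)cc(O)c1C | intermediate
5 | 4-(benzyloxy)-6-ethyl-5-methyl-2H-pyran-2-one | CCc1oc(=O)cc(OCc2ccccc2)c1C | intermediate
6 | 4-(benzyloxy)-3-bromo-6-ethyl-5-methyl-2H-pyran-2-one | CCc1oc(=O)c(Br)c(OCc2ccccc2)c1C | intermediate
7 | 4-(benzyloxy)-6-ethyl-3-(hydroxymethyl)-5-methyl-2H-pyran-2-one | CCc1oc(=O)c(CO)c(OCc2ccccc2)c1C | intermediate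
8 | 4-(benzyloxy)-3-(bromomethyl)-6-ethyl-5-methyl-2H-pyran-2-one | CCc1oc(=O)c(CBr)c(OCc2ccccc2)c1C | intermediate
9 | di-tert-butyl 3-oxopentanedioate | CC(C)(C)OC(=O)CC(=O)CC(=O)OC(C)(C)C | starting material
10 | di-tert-butyl 2-[(4-benzyloxy-6-ethyl-5-methyl-2-oxo-2H-pyran-3-yl)methyl]-3-oxopentanedioate (racemic, not isolated) | CC(C)(C)OC(=O)CC(=O)C(Cc1c(OCc2ccccc2)c(C)c(CC)oc1=O)C(=O)OC(C)(C)C | intermediate
11 | di-tert-butyl 2,4-bis[(4-benzyloxy-6-ethyl-5-methyl-2-oxo-2H-pyran-3-yl)methyl]-3-oxopentanedioate (diastereomer mixture) | CC(C)(C)OC(=O)C(Cc1c(OCc2ccccc2)c(C)c(CC)oc1=O)C(=O)C(Cc1c(OCc2ccccc2)c(C)c(CC)oc1=O)C(=O)OC(C)(C)C | intermediate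
12 | 2,4-bis[(4-benzyloxy-6-ethyl-5-methyl-2-oxo-2H-pyran-3-yl)methyl]-3-oxopentanedioic acid (not isolated) | OC(=O)C(Cc1c(OCc2ccccc2)c(C)c(CC)oc1=O)C(=O)C(Cc1c(OCc2ccccc2)c(C)c(CC)oc1=O)C(=O)O | intermediate
13 | 3,5-bis[(4-benzyloxy-6-ethyl-5-methyl-2-oxo-2H-pyran-3-yl)methyl]-4-hydroxy-2H-pyran-2,6(3H)-dione (C3 unspecified) | O=C1OC(=O)C(Cc2c(OCc3ccccc3)c(C)c(CC)oc2=O)=C(O)C1Cc1c(OCc2ccccc2)c(C)c(CC)oc1=O | intermediate
14 | 3,5-bis[(4-benzyloxy-6-ethyl-5-methyl-2-oxo-2H-pyran-3-yl)methyl]-4,6-bis(trimethylsilyloxy)-2H-pyran-2-one | C[Si](C)(C)Oc1oc(=O)c(Cc2c(OCc3ccccc3)c(C)c(CC)oc2=O)c(O[Si](C)(C)C)c1Cc1c(OCc2ccccc2)c(C)c(CC)oc1=O | intermediate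
15 | (R)-2-methylbutanoic acid | OC(=O)[C@H](C)CC | starting material
16 | (R)-1-(1H-imidazol-1-yl)-2-methylbutan-1-one (not isolated) | O=C([C@H](C)CC)n1ccnc1 | intermediate
17 | (R)-N-methoxy-N,2-dimethylbutanamide | CON(C)C(=O)[C@H](C)CC | intermediate
18 | ethoxyethyne | CCOC#C | starting material
19 | lithium ethoxyacetylide (not isolated) | [Li]C#COCC | intermediate
20 | lithium (4R)-1-ethoxy-3-[methoxy(methyl)amino]-4-methylhex-1-yn-3-olate (C3 unspecified, not isolated) | CCOC#CC(O[Li])([C@H](C)CC)N(C)OC | intermediate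
21 | (R)-1-ethoxy-4-methylhex-1-yn-3-one | CCOC#CC(=O)[C@H](C)CC | intermediate
22 | 8-ethoxy-7-[(R)-2-methylbutanoyl]-4,6-bis[(4-benzyloxy-6-ethyl-5-methyl-2-oxo-2H-pyran-3-yl)methyl]-1,5-bis(trimethylsilyloxy)-2-oxabicyclo[2.2.2]octa-5,7-dien-3-one (bridgeheads unspecified, not isolated) | C[Si](C)(C)OC12OC(=O)C(Cc3c(OCc4ccccc4)c(C)c(CC)oc3=O)(C(OCC)=C1C(=O)[C@H](C)CC)C(O[Si](C)(C)C)=C2Cc1c(OCc2ccccc2)c(C)c(CC)oc1=O | intermediate
23 | (R)-1-{2-ethoxy-3,5-bis[(4-benzyloxy-6-ethyl-5-methyl-2-oxo-2H-pyran-3-yl)methyl]-4,6-bis(trimethylsilyloxy)phenyl}-2-methylbutan-1-one (not isolated) | CCOc1c(C(=O)[C@H](C)CC)c(O[Si](C)(C)C)c(Cc2c(OCc3ccccc3)c(C)c(CC)oc2=O)c(O[Si](C)(C)C)c1Cc1c(OCc2ccccc2)c(C)c(CC)oc1=O | intermediate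
24 | (R)-1-{2-ethoxy-4,6-dihydroxy-3,5-bis[(4-benzyloxy-6-ethyl-5-methyl-2-oxo-2H-pyran-3-yl)methyl]phenyl}-2-methylbutan-1-one | CCOc1c(C(=O)[C@H](C)CC)c(O)c(Cc2c(OCc3ccccc3)c(C)c(CC)oc2=O)c(O)c1Cc1c(OCc2ccccc2)c(C)c(CC)oc1=O | intermediate
25 | (R)-1-{2,4,6-trihydroxy-3,5-bis[(6-ethyl-4-hydroxy-5-methyl-2-oxo-2H-pyran-3-yl)methyl]phenyl}-2-methylbutan-1-one | CCc1oc(=O)c(Cc2c(O)c(Cc3c(O)c(C)c(CC)oc3=O)c(O)c(C(=O)[C@H](C)CC)c2O)c(O)c1C | target

**Count**
Total steps: 13. Longest linear sequence: 11 steps (steps 1–9, 12, 13); steps 10 and 11 form the short ynone branch.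

**Steps most likely to fail**

1. Step 12 (proposed new method). The cycloaddition may fail to engage because both diene termini are fully substituted. Alternatively the silyl ketene acetal may hydrolyse, or the ynol ether may lose ethene, before the two bonds form. The fallback uses known chemistry and sets out from 4 and 15. Acid 15 is converted with oxalyl chloride and catalytic DMF to (R)-2-methylbutanoyl chloride F1. F1 acylates phloroglucinol under Friedel–Crafts conditions (AlCl3, PhNO2–CH2Cl2, 0 °C → rt) to give (R)-2-methyl-1-(2,4,6-trihydroxyphenyl)butan-1-one F2. Pyrone 4 is aminomethylated with dimethylmethyleneiminium iodide to 3-[(dimethylamino)methyl]-6-ethyl-4-hydroxy-5-methyl-2H-pyran-2-one F3. Heating F2 with two equivalents of F3 in dioxane should release dimethylamine and generate the 3-methylenepyran-2,4-dione, which the two free ring positions of the acylphloroglucinol capture. This methylene bridging of acylphloroglucinols with pyrone Mannich bases is an established reaction type, and it rejoins the route at the target 25.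

2. Step 8. The β-keto diacid may decarboxylate before the ring closes, and the vinylogous benzyl esters may be partly lost in trifluoroacetic acid. The fallback sets out from 8 and never passes through a free acid. Dimethyl 3-oxopentanedioate is transesterified with 2-(trimethylsilyl)ethanol (DMAP cat., PhMe, reflux, methanol distilled off) to bis[2-(trimethylsilyl)ethyl] 3-oxopentanedioate F4. F4 is alkylated twice with 8 as in step 7 to give bis[2-(trimethylsilyl)ethyl] 2,4-bis[(4-benzyloxy-6-ethyl-5-methyl-2-oxo-2H-pyran-3-yl)methyl]-3-oxopentanedioate F5. TBAF (THF, 0 °C) should cleave both esters to the bis(tetrabutylammonium) 2,4-bis[(4-benzyloxy-6-ethyl-5-methyl-2-oxo-2H-pyran-3-yl)methyl]-3-oxopentanedioate F6, which as a salt does not decarboxylate. Trifluoroacetic anhydride at −20 °C closes F6 directly to anhydride 13, where the route is rejoined.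

3. Step 13. The ethyl ether may cleave incompletely, prolonged Lewis acid exposure may scramble the diarylmethane bridges, and enolisation through the boron chelate may erode the stereocentre. The fallback sets out from 24 and separates the two tasks. Hydrogenolysis (H2, 10% Pd/C, EtOAc, rt) removes both benzyl groups under neutral conditions to give (R)-1-{2-ethoxy-4,6-dihydroxy-3,5-bis[(6-ethyl-4-hydroxy-5-methyl-2-oxo-2H-pyran-3-yl)methyl]phenyl}-2-methylbutan-1-one F7. The ortho-acyl ethyl ether of F7 is then dealkylated by chelation-directed iodide attack (MgI2·OEt2, PhMe–THF, 60 °C), which rejoins the route at 25.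

**Further compounds**
F1 | step 12 | (R)-2-methylbutanoyl chloride | ClC(=O)[C@H](C)CC
F2 | step 12 | (R)-2-methyl-1-(2,4,6-trihydroxyphenyl)butan-1-one | O=C([C@H](C)CC)c1c(O)cc(O)cc1O
F3 | step 12 | 3-[(dimethylamino)methyl]-6-ethyl-4-hydroxy-5-methyl-2H-pyran-2-one | CCc1oc(=O)c(CN(C)C)c(O)c1C
F4 | step 8 | bis[2-(trimethylsilyl)ethyl] 3-oxopentanedioate | C[Si](C)(C)CCOC(=O)CC(=O)CC(=O)OCC[Si](C)(C)C
F5 | step 8 | bis[2-(trimethylsilyl)ethyl] 2,4-bis[(4-benzyloxy-6-ethyl-5-methyl-2-oxo-2H-pyran-3-yl)methyl]-3-oxopentanedioate | C[Si](C)(C)CCOC(=O)C(Cc1c(OCc2ccccc2)c(C)c(CC)oc1=O)C(=O)C(Cc1c(OCc2ccccc2)c(C)c(CC)oc1=O)C(=O)OCC[Si](C)(C)C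
F6 | step 8 | bis(tetrabutylammonium) 2,4-bis[(4-benzyloxy-6-ethyl-5-methyl-2-oxo-2H-pyran-3-yl)methyl]-3-oxopentanedioate | [O-]C(=O)C(Cc1c(OCc2ccccc2)c(C)c(CC)oc1=O)C(=O)C(Cc1c(OCc2ccccc2)c(C)c(CC)oc1=O)C([O-])=O.CCCC[N+](CCCC)(CCCC)CCCC.CCCC[N+](CCCC)(CCCC)CCCC
F7 | step 13 | (R)-1-{2-ethoxy-4,6-dihydroxy-3,5-bis[(6-ethyl-4-hydroxy-5-methyl-2-oxo-2H-pyran-3-yl)methyl]phenyl}-2-methylbutan-1-one | CCOc1c(C(=O)[C@H](C)CC)c(O)c(Cc2c(O)c(C)c(CC)oc2=O)c(O)c1Cc1c(O)c(C)c(CC)oc1=O
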